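**Plan**

- Retrosynthesis: the three aryl silyl ethers are removed first, then ring C is cut at C3–C4, then the O1–C2 ether, and on ring B the C5'–C(allyl) bond and the 4'-O-methyl bond.
- Enabling feature: in ring C the C4 ketone sits directly beside the fully substituted carbinol C3 that carries ring B. This α-ketol is what results when an acyl anion made from a ring A aldehyde adds to a ring B aryl ketone.
- Forward: gallacetophenone is made into the ring B bromoketone (4-O-prenylation, Claisen shift to C5, 4-O-methylation, silylation/bromination), which is joined through O1–C2 to the ring A salicylaldehyde.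
- Ring C is the only ring formed, and it closes last, by the C3–C4 bond; desilylation then gives the target.
- Stereochemistry: C3 (R) is the only stereocentre. It is set in the ring closure by a chiral triazolium-derived carbene and carries no hydrogen, so it cannot epimerise afterwards.

Key step: step 7

Assumption: the (5aR,10bS) antipode of the aminoindanol-derived precatalyst is taken to give the (3R)-ketol; should a trial run show the opposite sense, the equally available (5aS,10bR) salt is used in step 7 and nothing else changes.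

**Route**

Step 1
Reactants: 1 gallacetophenone (1-(2,3,4-trihydroxyphenyl)ethanone); 2 prenyl bromide (1-bromo-3-methylbut-2-ene)
Product: 3 1-[2,3-dihydroxy-4-(3-methylbut-2-en-1-yloxy)phenyl]ethanone
Conditions: NaHCO3, DMF, rt to 40 °C
Reagents that add atoms: none
Why: Williamson etherification under a weak base should alkylate only the 4-OH, the most acidic phenol (para to the acetyl group), while the 2-OH is held in a hydrogen bond to the carbonyl and the 3-OH is less acidic.

Step 2
Reactants: 3 1-[2,3-dihydroxy-4-(3-methylbut-2-en-1-yloxy)phenyl]ethanone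
Product: 5 1-[2,3,4-trihydroxy-5-(2-methylbut-3-en-2-yl)phenyl]ethanone, via ortho-dienone 4 (not isolated)
Conditions: PhNEt2, 190 °C, argon
Reagents that add atoms: none
Why: The aromatic Claisen rearrangement ([3,3]-sigmatropic shift) of the aryl prenyl ether should deliver the inverted 1,1-dimethylallyl unit to C5, the only open ortho position (C3 carries oxygen, the para carbon carries the acetyl group), and tautomerisation of dienone 4 restores the arene, the weakly basic amine solvent holding back acid-promoted cyclisation of the new phenol onto its alkene.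

Step 3
Reactants: 5 1-[2,3,4-trihydroxy-5-(2-methylbut-3-en-2-yl)phenyl]ethanone
Product: 6 1-[2,3-dihydroxy-4-methoxy-5-(2-methylbut-3-en-2-yl)phenyl]ethanone
Conditions: Na2B4O7·10H2O, NaOH, Me2SO4, H2O, rt; then aq HCl
Reagents that add atoms: dimethyl sulfate, COS(=O)(=O)OC
Why: Borate-templated regioselective O-methylation, established for gallacetophenone itself, should methylate only O-4, because the central 3-OH is tied into a cyclic borate with either neighbour and the 2-OH is chelated to the ketone, leaving the 4-phenoxide to meet the small electrophile although it is flanked by the quaternary carbon.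

Step 4
Reactants: 6 1-[2,3-dihydroxy-4-methoxy-5-(2-methylbut-3-en-2-yl)phenyl]ethanone
Product: 8 2-bromo-1-[2,3-bis(tert-butyldimethylsilyloxy)-4-methoxy-5-(2-methylbut-3-en-2-yl)phenyl]ethanone, via tris-silyl enol ether 7 (not isolated)
Conditions: tert-butyldimethylsilyl triflate, Et3N, CH2Cl2, 0 °C to rt; aqueous NaHCO3 wash; crude enol ether, then N-bromosuccinimide, THF, −78 to 0 °C
Reagents that add atoms: tert-butyldimethylsilyl triflate, CC(C)(C)[Si](C)(C)OS(=O)(=O)C(F)(F)F; N-bromosuccinimide, O=C1CCC(=O)N1Br
Why: Silyl triflate with amine base should silylate both phenols and convert the methyl ketone into its silyl enol ether in one operation, and electrophilic bromination of that enol ether by N-bromosuccinimide is far faster than attack on the hindered monosubstituted alkene or the arene, so the α-bromoketone forms without free bromine and with no free phenol ever next to a silyl ether.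

Step 5
Reactants: 9 2,4-dihydroxybenzaldehyde
Product: 10 2-hydroxy-4-(triisopropylsilyloxy)benzaldehyde
Conditions: triisopropylsilyl chloride, imidazole, CH2Cl2, 0 °C
Reagents that add atoms: triisopropylsilyl chloride, CC(C)[Si](Cl)(C(C)C)C(C)C
Why: Selective phenol silylation should take the 4-OH only, since the 2-OH is hydrogen-bonded to the formyl group; the triisopropylsilyl ether is chosen because it should resist the carbonate base of the next step better than a smaller silyl group.

Step 6
Reactants: 8 2-bromo-1-[2,3-bis(tert-butyldimethylsilyloxy)-4-methoxy-5-(2-methylbut-3-en-2-yl)phenyl]ethanone; 10 2-hydroxy-4-(triisopropylsilyloxy)benzaldehyde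
Product: 11 2-{2-[2,3-bis(tert-butyldimethylsilyloxy)-4-methoxy-5-(2-methylbut-3-en-2-yl)phenyl]-2-oxoethoxy}-4-(triisopropylsilyloxy)benzaldehyde
Conditions: K2CO3, acetone, 0 °C to rt
Reagents that add atoms: none
Why: Williamson etherification of the salicylaldehyde phenoxide with a phenacyl-type bromide is an SN2 reaction fast enough at room temperature that the aryl silyl ethers should survive and the Rap–Stoermer aldol closure of the product should not set in.

Step 7
Reactants: 11 2-{2-[2,3-bis(tert-butyldimethylsilyloxy)-4-methoxy-5-(2-methylbut-3-en-2-yl)phenyl]-2-oxoethoxy}-4-(triisopropylsilyloxy)benzaldehyde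
Product: 12 (3R)-3-[2,3-bis(tert-butyldimethylsilyloxy)-4-methoxy-5-(2-methylbut-3-en-2-yl)phenyl]-3-hydroxy-7-(triisopropylsilyloxy)-2,3-dihydro-4H-chromen-4-one
Conditions: (5aR,10bS)-5a,10b-dihydro-2-(pentafluorophenyl)-4H,6H-indeno[2,1-b][1,2,4]triazolo[4,3-d][1,4]oxazinium tetrafluoroborate (15 mol %), Et3N (15 mol %), toluene, rt, argon
Reagents that add atoms: none
Why: The carbene freed from the triazolium salt by Et3N adds to the aldehyde of 11, proton transfer gives the enaminol (an acyl anion equivalent at C4), this attacks the tethered ketone carbon C3, and collapse of the adduct expels the carbene to leave the C4 ketone beside the C3 carbinol. The closest known reaction is the carbene-catalysed intramolecular crossed aldehyde–ketone benzoin of 2-(2-oxo-2-arylethoxy)benzaldehydes to 3-aryl-3-hydroxychroman-4-ones. Ring C closes in a 6-exo-trig mode, the acceptor carbonyl oxygen staying outside the new ring. C3 is set under catalyst control: the indane wall of the carbene shields one face of the enaminol and a hydrogen bond from its hydroxyl to the incoming ketone oxygen orders the transition state, so one enantioface of the ketone is attacked and the (R)-carbinol should result. The step needs the aldehyde as sole donor and the ketone as sole acceptor, which the substrate secures because a ketone cannot form the enaminol and the six-membered tether lets addition to the hindered, electron-rich ketone outrun aldehyde dimerisation. The acidic C2 methylene is kept from aldol closure to the 2-aroylbenzofuran by the weak base that the acidic N-pentafluorophenyl salt permits.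

Step 8
Reactants: 12 (3R)-3-[2,3-bis(tert-butyldimethylsilyloxy)-4-methoxy-5-(2-methylbut-3-en-2-yl)phenyl]-3-hydroxy-7-(triisopropylsilyloxy)-2,3-dihydro-4H-chromen-4-one
Product: 13 (3R)-3-[2,3-dihydroxy-4-methoxy-5-(2-methylbut-3-en-2-yl)phenyl]-3,7-dihydroxy-2,3-dihydro-4H-chromen-4-one (CNP0274064.1)
Conditions: Bu4NF, AcOH, THF, 0 °C to rt, argon
Reagents that add atoms: none
Why: Fluoride-mediated desilylation should cleave all three aryl silyl ethers, and the acetic acid buffer protonates each phenoxide as it forms so that the base-sensitive tertiary α-ketol does not undergo α-ketol rearrangement; C3 has no hydrogen and is untouched.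

**Compound list**

1 | gallacetophenone, 1-(2,3,4-trihydroxyphenyl)ethanone | CC(=O)c1ccc(O)c(O)c1O | starting material
2 | prenyl bromide, 1-bromo-3-methylbut-2-ene | CC(C)=CCBr | starting material
3 | 1-[2,3-dihydroxy-4-(3-methylbut-2-en-1-yloxy)phenyl]ethanone | CC(=O)c1ccc(OCC=C(C)C)c(O)c1O | intermediate
4 | 4-acetyl-2,3-dihydroxy-6-(2-methylbut-3-en-2-yl)cyclohexa-2,4-dien-1-one (ortho-dienone, racemic at C6, not isolated) | CC(=O)C1=CC(C(C)(C)C=C)C(=O)C(O)=C1O | intermediate
5 | 1-[2,3,4-trihydroxy-5-(2-methylbut-3-en-2-yl)phenyl]ethanone | CC(=O)c1cc(C(C)(C)C=C)c(O)c(O)c1O | intermediate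
6 | 1-[2,3-dihydroxy-4-methoxy-5-(2-methylbut-3-en-2-yl)phenyl]ethanone | CC(=O)c1cc(C(C)(C)C=C)c(OC)c(O)c1O | intermediate
7 | tert-butyldimethylsilyl enol ether of 1-[2,3-bis(tert-butyldimethylsilyloxy)-4-methoxy-5-(2-methylbut-3-en-2-yl)phenyl]ethanone (not isolated) | C=C(O[Si](C)(C)C(C)(C)C)c1cc(C(C)(C)C=C)c(OC)c(O[Si](C)(C)C(C)(C)C)c1O[Si](C)(C)C(C)(C)C | intermediate
8 | 2-bromo-1-[2,3-bis(tert-butyldimethylsilyloxy)-4-methoxy-5-(2-methylbut-3-en-2-yl)phenyl]ethanone | O=C(CBr)c1cc(C(C)(C)C=C)c(OC)c(O[Si](C)(C)C(C)(C)C)c1O[Si](C)(C)C(C)(C)C | intermediate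
9 | 2,4-dihydroxybenzaldehyde | O=Cc1ccc(O)cc1O | starting material
10 | 2-hydroxy-4-(triisopropylsilyloxy)benzaldehyde | O=Cc1ccc(O[Si](C(C)C)(C(C)C)C(C)C)cc1O | intermediate
11 | 2-{2-[2,3-bis(tert-butyldimethylsilyloxy)-4-methoxy-5-(2-methylbut-3-en-2-yl)phenyl]-2-oxoethoxy}-4-(triisopropylsilyloxy)benzaldehyde | O=Cc1ccc(O[Si](C(C)C)(C(C)C)C(C)C)cc1OCC(=O)c1cc(C(C)(C)C=C)c(OC)c(O[Si](C)(C)C(C)(C)C)c1O[Si](C)(C)C(C)(C)C | intermediate
12 | (3R)-3-[2,3-bis(tert-butyldimethylsilyloxy)-4-methoxy-5-(2-methylbut-3-en-2-yl)phenyl]-3-hydroxy-7-(triisopropylsilyloxy)-2,3-dihydro-4H-chromen-4-one | C=CC(C)(C)c1cc([C@@]2(O)COc3cc(O[Si](C(C)C)(C(C)C)C(C)C)ccc3C2=O)c(O[Si](C)(C)C(C)(C)C)c(O[Si](C)(C)C(C)(C)C)c1OC | intermediate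
13 | (3R)-3-[2,3-dihydroxy-4-methoxy-5-(2-methylbut-3-en-2-yl)phenyl]-3,7-dihydroxy-2,3-dihydro-4H-chromen-4-one | C=CC(C)(C)c1cc([C@@]2(O)COc3cc(O)ccc3C2=O)c(O)c(O)c1OC | target

**Step count**

Total: 8 steps. Longest linear sequence: 7 steps (steps 1, 2, 3, 4, 6, 7, 8); step 5 is the one-step side branch for ring A.

**Steps most likely to fail, with fallbacks**

Step 7. Carbene addition to the ring B ketone may be slow, because the ketone is electron-rich and flanked by an ortho silyloxy group; base-mediated aldol closure or poor enantioface discrimination could then take over. The fallback gives up asymmetric induction and obtains the stereocentre by resolution. It sets out from 11, which is cyclised with the small achiral carbene from 2-(pentafluorophenyl)-6,7-dihydro-5H-pyrrolo[2,1-c][1,2,4]triazol-2-ium tetrafluoroborate and Et3N in toluene. This should give the racemic 3-hydroxychroman-4-one tris-silyl ether F1. Preparative chromatography of F1 on a chiral stationary phase (amylose tris(3,5-dimethylphenylcarbamate)) would supply the (R)-enantiomer, and the route is rejoined at 12.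

Step 3. Methylation may stray to O-3 or O-2 or run on to a dimethyl ether, because the wanted O-4 is shielded by the neighbouring quaternary carbon. The fallback replaces the transient borate by a covalent catechol ketal and sets out from 3.
- Dichlorodiphenylmethane with K2CO3 in MeCN should give 1-[2,2-diphenyl-7-(3-methylbut-2-en-1-yloxy)-1,3-benzodioxol-4-yl]ethanone F2.
- Claisen rearrangement of F2 in PhNEt2 at 190 °C would pass through the ketal-protected ortho-dienone F3 to 1-[7-hydroxy-6-(2-methylbut-3-en-2-yl)-2,2-diphenyl-1,3-benzodioxol-4-yl]ethanone F4, whose only free hydroxyl is the one to be methylated.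
- MeI and K2CO3 in acetone should then give 1-[7-methoxy-6-(2-methylbut-3-en-2-yl)-2,2-diphenyl-1,3-benzodioxol-4-yl]ethanone F5.
- Hydrolysis of the ketal in hot aqueous acetic acid would release the catechol, and the route is rejoined at 6.

Step 6. The carbonate base may carry the freshly formed keto-aldehyde on to aldol condensation (2-aroylbenzofuran formation). The fallback runs the etherification with ring A at the alcohol oxidation level, so that no aldehyde is present while base is, and sets out from 10.
- NaBH4 in MeOH at 0 °C should give 2-(hydroxymethyl)-5-(triisopropylsilyloxy)phenol F6.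
- Alkylation of the phenol of F6 with 8 (K2CO3, acetone, rt) would give 1-[2,3-bis(tert-butyldimethylsilyloxy)-4-methoxy-5-(2-methylbut-3-en-2-yl)phenyl]-2-[2-(hydroxymethyl)-5-(triisopropylsilyloxy)phenoxy]ethanone F7.
- Oxidation of the benzylic alcohol of F7 with MnO2 in CH2Cl2 should give the aldehyde, and the route is rejoined at 11.

**Further compounds**

F1 | step 7 | racemic 3-[2,3-bis(tert-butyldimethylsilyloxy)-4-methoxy-5-(2-methylbut-3-en-2-yl)phenyl]-3-hydroxy-7-(triisopropylsilyloxy)-2,3-dihydro-4H-chromen-4-one | C=CC(C)(C)c1cc(C2(O)COc3cc(O[Si](C(C)C)(C(C)C)C(C)C)ccc3C2=O)c(O[Si](C)(C)C(C)(C)C)c(O[Si](C)(C)C(C)(C)C)c1OC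
F2 | step 3 | 1-[2,2-diphenyl-7-(3-methylbut-2-en-1-yloxy)-1,3-benzodioxol-4-yl]ethanone | CC(=O)c1ccc(OCC=C(C)C)c2OC(c3ccccc3)(c3ccccc3)Oc12
F3 | step 3 | ketal-protected ortho-dienone, 2,3-(diphenylmethylenedioxy)-4-acetyl-6-(2-methylbut-3-en-2-yl)cyclohexa-2,4-dien-1-one (not isolated) | CC(=O)C1=CC(C(C)(C)C=C)C(=O)C2=C1OC(c3ccccc3)(c3ccccc3)O2
F4 | step 3 | 1-[7-hydroxy-6-(2-methylbut-3-en-2-yl)-2,2-diphenyl-1,3-benzodioxol-4-yl]ethanone | CC(=O)c1cc(C(C)(C)C=C)c(O)c2OC(c3ccccc3)(c3ccccc3)Oc12
F5 | step 3 | 1-[7-methoxy-6-(2-methylbut-3-en-2-yl)-2,2-diphenyl-1,3-benzodioxol-4-yl]ethanone | CC(=O)c1cc(C(C)(C)C=C)c(OC)c2OC(c3ccccc3)(c3ccccc3)Oc12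
F6 | step 6 | 2-(hydroxymethyl)-5-(triisopropylsilyloxy)phenol | OCc1ccc(O[Si](C(C)C)(C(C)C)C(C)C)cc1O
F7 | step 6 | 1-[2,3-bis(tert-butyldimethylsilyloxy)-4-methoxy-5-(2-methylbut-3-en-2-yl)phenyl]-2-[2-(hydroxymethyl)-5-(triisopropylsilyloxy)phenoxy]ethanone | OCc1ccc(O[Si](C(C)C)(C(C)C)C(C)C)cc1OCC(=O)c1cc(C(C)(C)C=C)c(OC)c(O[Si](C)(C)C(C)(C)C)c1O[Si](C)(C)C(C)(C)C
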